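**Retrosynthetic overview**
1. 22 ⇐ 21 by acylation of the C2 hydroxyl only; 21 ⇐ 18 by turning the E allylic alcohol C13=C14–C15OH into the 13S vinyl carbinol (Sharpless epoxidation, iodination, zinc-induced epoxide opening).
2. 18 ⇐ 17 ⇐ 16: one radical cascade on an open chain closes ring A first (bond C4–C5) and ring B last (bond C9–C10); loss of PhSO2 from C7 leaves the C7=C8 alkene.
3. 16 ⇐ allylic sulfone 14 (C7–C9, C11–C17, from geraniol) + allylic bromide 9 (C1–C6, C18–C20), joined at C6–C7 by sulfone alkylation.
4. 9 ⇐ (R)-epichlorohydrin (C1–C3, source of the C2 centre) + isopropenyl Grignard (C4, C18, C19) + acetylide (C10, C5), then Zr-catalysed carboalumination (C20) and formaldehyde (C6).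
5. Enabling feature: ring B has its only double bond at C7=C8, allylic to C9, which is bonded to ring-fusion carbon C10; the open chain can therefore carry C9=C8–C7(SO2Ph) as an allyl sulfone that takes the C10 radical at C9 and re-forms the alkene at C7=C8. In ring A the oxygen-bearing C2 is 1,3 to the gem-dimethyl carbon C4, so a methallyl carbinol supplies the C4 radical and its C2 centre directs the fold.

Key step: step 11

Remark: C1–C20 are the labdane numbers of the target and are used for all intermediates; 1, 10 and all reagents are taken as commercial; 16 is carried as both epimers at C7, a centre that becomes sp2 in step 11.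

**Route**

Step 1
Reactants: 1 (R)-epichlorohydrin
Product: 3 (2R)-2-(2-methylprop-2-en-1-yl)oxirane, via chlorohydrin 2 (not isolated)
Conditions: CH2=C(Me)MgBr, CuI (10 mol %), THF, −40 to 0 °C; then aq NaOH, rt; distillation
Reagents that add atoms: isopropenylmagnesium bromide C=C(C)[Mg]Br
Why: Copper-catalysed Grignard opening of the epoxide at its CH2 terminus and Williamson closure of the chlorohydrin break no bond to the stereocentre, so the R configuration of 1 becomes C2.

Step 2
Reactants: 3 (2R)-2-(2-methylprop-2-en-1-yl)oxirane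
Product: 4 (4R)-6-methylhept-6-en-1-yn-4-ol
Conditions: HC≡CLi·H2NCH2CH2NH2, DMSO, 0 °C to rt; H2O
Reagents that add atoms: lithium acetylide (ethylenediamine complex) [Li]C#C
Why: SN2 opening of the terminal epoxide at the unsubstituted carbon by acetylide leaves the carbinol centre untouched and brings in C10 and C5 as an alkyne.

Step 3
Reactants: 4 (4R)-6-methylhept-6-en-1-yn-4-ol
Product: 5 tert-butyldimethyl{[(4R)-6-methylhept-6-en-1-yn-4-yl]oxy}silane
Conditions: TBSCl, imidazole, DMF, rt
Reagents that add atoms: tert-butyldimethylsilyl chloride CC(C)(C)[Si](C)(C)Cl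
Why: Standard imidazole-promoted silylation masks the C2 hydroxyl as a bulky ether that later steers the ring A fold.

Step 4
Reactants: 5 tert-butyldimethyl{[(4R)-6-methylhept-6-en-1-yn-4-yl]oxy}silane
Product: 8 (2E,5R)-5-[(tert-butyldimethylsilyl)oxy]-3,7-dimethylocta-2,7-dien-1-ol, via alkenyldimethylalane 6 (not isolated), via lithium alkenylaluminate 7 (not isolated)
Conditions: Me3Al, Cp2ZrCl2 (25 mol %), CH2Cl2, 0 °C to rt; evaporate; n-BuLi, THF, −78 to 0 °C; (CH2O)n, rt; aq Rochelle salt
Reagents that add atoms: trimethylaluminium C[Al](C)C; formaldehyde (as paraformaldehyde) C=O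
Why: Negishi carboalumination adds Me and Al syn across the terminal alkyne with Al on the terminal carbon, and hydroxymethylation of the derived aluminate proceeds with retention, which fixes the E C5=C10 geometry while the 1,1-disubstituted alkene stays inert.

Step 5
Reactants: 8 (2E,5R)-5-[(tert-butyldimethylsilyl)oxy]-3,7-dimethylocta-2,7-dien-1-ol
Product: 9 {[(4R,6E)-8-bromo-2,6-dimethylocta-1,6-dien-4-yl]oxy}(tert-butyl)dimethylsilane
Conditions: CBr4, PPh3, CH2Cl2, 0 °C
Reagents that add atoms: carbon tetrabromide BrC(Br)(Br)Br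
Why: Appel bromination converts the primary allylic alcohol under neutral conditions that spare the silyl ether and both alkenes.

Step 6
Reactants: 10 geraniol
Product: 11 tert-butyl{[(2E)-3,7-dimethylocta-2,6-dien-1-yl]oxy}diphenylsilane
Conditions: TBDPSCl, imidazole, DMF, rt
Reagents that add atoms: tert-butyldiphenylsilyl chloride CC(C)(C)[Si](Cl)(c1ccccc1)c1ccccc1
Why: Standard silylation gives a robust primary allylic ether that survives oxidation, carbanion and radical steps.

Step 7
Reactants: 11 tert-butyl{[(2E)-3,7-dimethylocta-2,6-dien-1-yl]oxy}diphenylsilane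
Product: 12 (2E,6E)-8-[(tert-butyldiphenylsilyl)oxy]-2,6-dimethylocta-2,6-dien-1-ol
Conditions: SeO2 (cat.), t-BuOOH, salicylic acid (cat.), CH2Cl2, rt
Reagents that add atoms: tert-butyl hydroperoxide CC(C)(C)OO
Why: Sharpless SeO2/t-BuOOH allylic oxidation (ene then [2,3] shift) is selective for the E methyl of the terminal trisubstituted alkene, the oxygen-substituted C13=C14 alkene being deactivated.

Step 8
Reactants: 12 (2E,6E)-8-[(tert-butyldiphenylsilyl)oxy]-2,6-dimethylocta-2,6-dien-1-ol
Product: 13 {[(2E,6E)-8-bromo-3,7-dimethylocta-2,6-dien-1-yl]oxy}(tert-butyl)diphenylsilane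
Conditions: CBr4, PPh3, CH2Cl2, 0 °C
Reagents that add atoms: carbon tetrabromide BrC(Br)(Br)Br
Why: Appel bromination of the primary allylic alcohol proceeds without allylic transposition or loss of alkene geometry.

Step 9
Reactants: 13 {[(2E,6E)-8-bromo-3,7-dimethylocta-2,6-dien-1-yl]oxy}(tert-butyl)diphenylsilane
Product: 14 tert-butyl{[(2E,6E)-3,7-dimethyl-8-(phenylsulfonyl)octa-2,6-dien-1-yl]oxy}diphenylsilane
Conditions: PhSO2Na, DMF, rt
Reagents that add atoms: sodium benzenesulfinate [Na+].[O-]S(=O)c1ccccc1
Why: SN2 S-alkylation of sulfinate by the primary allylic bromide gives the allylic sulfone with the E alkene intact.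

Step 10
Reactants: 14 tert-butyl{[(2E,6E)-3,7-dimethyl-8-(phenylsulfonyl)octa-2,6-dien-1-yl]oxy}diphenylsilane; 9 {[(4R,6E)-8-bromo-2,6-dimethylocta-1,6-dien-4-yl]oxy}(tert-butyl)dimethylsilane
Product: 16 tert-butyl{[(2E,6E,10E,13R)-13-[(tert-butyldimethylsilyl)oxy]-3,7,11,15-tetramethyl-8-(phenylsulfonyl)hexadeca-2,6,10,15-tetraen-1-yl]oxy}diphenylsilane (both epimers at the sulfone carbon, labdane C7), via lithiated sulfone 15 (not isolated)
Conditions: n-BuLi, THF, −78 °C; then 9, −78 to −20 °C
Reagents that add atoms: none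
Why: Biellmann-type coupling, in which the sulfonyl-stabilised allyl anion is alkylated at its α carbon by the primary allylic bromide, joins C6 to C7; the new C7 centre is not controlled and need not be.

Step 11
Reactants: 16 tert-butyl{[(2E,6E,10E,13R)-13-[(tert-butyldimethylsilyl)oxy]-3,7,11,15-tetramethyl-8-(phenylsulfonyl)hexadeca-2,6,10,15-tetraen-1-yl]oxy}diphenylsilane
Product: 17 (2R,5R,9R,10R,13E)-2-[(tert-butyldimethylsilyl)oxy]-15-[(tert-butyldiphenylsilyl)oxy]labda-7,13-diene
Conditions: Fe(acac)3 (30 mol %), PhSiH3 (slow addition), EtOH/(CH2OH)2, 0.01 M, 60 °C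
Reagents that add atoms: none
Why: Proposed new method: an iron hydride formed from Fe(acac)3 and PhSiH3 should transfer a hydrogen atom to the CH2 terminus of the 1,1-disubstituted alkene of 16, the tertiary C4 radical then adds to C5, the C10 radical so formed adds to C9, and the C8 radical expels PhSO2• from C7 to leave the C7=C8 double bond, while divalent iron reduces PhSO2• to sulfinate and so returns trivalent iron. The closest known reaction types are the iron/phenylsilane hydrogen-atom-transfer radical polyene cyclization that ends on an electron-poor alkene and the radical allylation by allyl sulfones (addition followed by β-fragmentation); their union on an unactivated polyprenyl chain, with the sulfone as a traceless terminator, is the new element. Ring A closes in the 6-endo-trig mode (C4 onto C5) and ring B in the 6-endo-trig mode (C10 onto C9), each preferred to 5-exo because the nearer alkene carbon carries a methyl group and attack there would join two fully substituted carbons and give a secondary radical. C5 and C10 should arise trans through the chair–chair fold of the E C5=C10 alkene, C9 should get its side chain equatorial from the E geometry of C8=C9, and the absolute sense of all three is set by the C2 silyloxy group, which stays equatorial in the ring A chair because an axial position would clash with the axial methyl on C4 and with C20. The step needs chemoselective initiation, secured by the steric and radical-stability preference of hydrogen-atom transfer for the 1,1-disubstituted alkene over the three trisubstituted ones, and fragmentation faster than reduction of the C8 radical, secured by the weak allylic C–S bond, high dilution and slow silane addition; both C7 epimers of 16 should converge because C7 becomes sp2.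

Step 12
Reactants: 17 (2R,5R,9R,10R,13E)-2-[(tert-butyldimethylsilyl)oxy]-15-[(tert-butyldiphenylsilyl)oxy]labda-7,13-diene
Product: 18 (2R,5R,9R,10R,13E)-labda-7,13-diene-2,15-diol
Conditions: TBAF, THF, rt to 40 °C
Reagents that add atoms: none
Why: Fluoride cleaves both silyl ethers through Si–F bond formation without touching either alkene.

Step 13
Reactants: 18 (2R,5R,9R,10R,13E)-labda-7,13-diene-2,15-diol
Product: 19 (2R,5R,9R,10R,13S,14S)-13,14-epoxylabd-7-ene-2,15-diol
Conditions: Ti(OiPr)4 (10 mol %), L-(+)-diethyl tartrate (12 mol %), t-BuOOH, 4 Å MS, CH2Cl2, −20 °C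
Reagents that add atoms: tert-butyl hydroperoxide CC(C)(C)OO
Why: Sharpless asymmetric epoxidation acts only on the allylic alcohol and, with L-(+)-tartrate on an E trisubstituted allylic alcohol, should deliver oxygen to the face that gives the 13S,14S epoxide (reagent control, as for geraniol).

Step 14
Reactants: 19 (2R,5R,9R,10R,13S,14S)-13,14-epoxylabd-7-ene-2,15-diol
Product: 20 (2R,5R,9R,10R,13S,14R)-13,14-epoxy-15-iodolabd-7-en-2-ol
Conditions: PPh3, I2, imidazole, THF, 0 °C
Reagents that add atoms: iodine II
Why: Appel-type iodination is selective for the primary alcohol because SN2 at the equatorial C2 carbinol would need axial approach past the two syn-axial methyl groups.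

Step 15
Reactants: 20 (2R,5R,9R,10R,13S,14R)-13,14-epoxy-15-iodolabd-7-en-2-ol
Product: 21 (2R,5R,9R,10R,13S)-labda-7,14-diene-2,13-diol
Conditions: Zn dust, AcOH, EtOH, rt to 50 °C
Reagents that add atoms: none
Why: Zinc insertion into the C–I bond and β-elimination open the epoxide (reductive 1,3-transposition) to the vinyl carbinol; the C13–O bond is not broken, so 13S is retained.

Step 16
Reactants: 21 (2R,5R,9R,10R,13S)-labda-7,14-diene-2,13-diol
Product: 22 (2R,5R,9R,10R,13S)-13-hydroxylabda-7,14-dien-2-yl 3-methylbut-2-enoate (CNP0252389.1)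
Conditions: 3-methylbut-2-enoyl chloride, pyridine, DMAP (cat.), CH2Cl2, 0 °C to rt
Reagents that add atoms: 3-methylbut-2-enoyl chloride CC(C)=CC(Cl)=O
Why: DMAP-catalysed acylation takes place at the unhindered secondary C2 hydroxyl, while the tertiary allylic C13 hydroxyl does not react under these conditions.

**Compound list**
1 | (R)-epichlorohydrin [(2R)-2-(chloromethyl)oxirane] | ClC[C@H]1CO1 | starting material
2 | (2R)-1-chloro-4-methylpent-4-en-2-ol | C=C(C)C[C@@H](O)CCl | intermediate
3 | (2R)-2-(2-methylprop-2-en-1-yl)oxirane | C=C(C)C[C@@H]1CO1 | intermediate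
4 | (4R)-6-methylhept-6-en-1-yn-4-ol | C=C(C)C[C@@H](O)CC#C | intermediate
5 | tert-butyldimethyl{[(4R)-6-methylhept-6-en-1-yn-4-yl]oxy}silane | C=C(C)C[C@@H](O[Si](C)(C)C(C)(C)C)CC#C | intermediate
6 | {(1E,4R)-4-[(tert-butyldimethylsilyl)oxy]-2,6-dimethylhepta-1,6-dien-1-yl}dimethylalane | C=C(C)C[C@@H](O[Si](C)(C)C(C)(C)C)C/C(C)=C/[Al](C)C | intermediate
7 | lithium butyl{(1E,4R)-4-[(tert-butyldimethylsilyl)oxy]-2,6-dimethylhepta-1,6-dien-1-yl}dimethylaluminate | [Li+].C=C(C)C[C@@H](O[Si](C)(C)C(C)(C)C)C/C(C)=C/[Al-](C)(C)CCCC | intermediate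
8 | (2E,5R)-5-[(tert-butyldimethylsilyl)oxy]-3,7-dimethylocta-2,7-dien-1-ol | C=C(C)C[C@@H](O[Si](C)(C)C(C)(C)C)C/C(C)=C/CO | intermediate
9 | {[(4R,6E)-8-bromo-2,6-dimethylocta-1,6-dien-4-yl]oxy}(tert-butyl)dimethylsilane | C=C(C)C[C@@H](O[Si](C)(C)C(C)(C)C)C/C(C)=C/CBr | intermediate
10 | geraniol [(2E)-3,7-dimethylocta-2,6-dien-1-ol] | CC(C)=CCC/C(C)=C/CO | starting material
11 | tert-butyl{[(2E)-3,7-dimethylocta-2,6-dien-1-yl]oxy}diphenylsilane | CC(C)=CCC/C(C)=C/CO[Si](c1ccccc1)(c1ccccc1)C(C)(C)C | intermediate
12 | (2E,6E)-8-[(tert-butyldiphenylsilyl)oxy]-2,6-dimethylocta-2,6-dien-1-ol | OC/C(C)=C/CC/C(C)=C/CO[Si](c1ccccc1)(c1ccccc1)C(C)(C)C | intermediate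
13 | {[(2E,6E)-8-bromo-3,7-dimethylocta-2,6-dien-1-yl]oxy}(tert-butyl)diphenylsilane | BrC/C(C)=C/CC/C(C)=C/CO[Si](c1ccccc1)(c1ccccc1)C(C)(C)C | intermediate
14 | tert-butyl{[(2E,6E)-3,7-dimethyl-8-(phenylsulfonyl)octa-2,6-dien-1-yl]oxy}diphenylsilane | O=S(=O)(c1ccccc1)C/C(C)=C/CC/C(C)=C/CO[Si](c1ccccc1)(c1ccccc1)C(C)(C)C | intermediate
15 | 14 lithiated at the sulfonyl-bearing carbon | [Li]C(S(=O)(=O)c1ccccc1)/C(C)=C/CC/C(C)=C/CO[Si](c1ccccc1)(c1ccccc1)C(C)(C)C | intermediate
16 | tert-butyl{[(2E,6E,10E,13R)-13-[(tert-butyldimethylsilyl)oxy]-3,7,11,15-tetramethyl-8-(phenylsulfonyl)hexadeca-2,6,10,15-tetraen-1-yl]oxy}diphenylsilane (both C8 epimers) | C=C(C)C[C@@H](O[Si](C)(C)C(C)(C)C)C/C(C)=C/CC(S(=O)(=O)c1ccccc1)/C(C)=C/CC/C(C)=C/CO[Si](c1ccccc1)(c1ccccc1)C(C)(C)C | intermediate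
17 | (2R,5R,9R,10R,13E)-2-[(tert-butyldimethylsilyl)oxy]-15-[(tert-butyldiphenylsilyl)oxy]labda-7,13-diene | CC(C)(C)[Si](c1ccccc1)(c1ccccc1)OC/C=C(\C)CC[C@@H]1C(C)=CC[C@@H]2C(C)(C)C[C@@H](O[Si](C)(C)C(C)(C)C)C[C@@]12C | intermediate
18 | (2R,5R,9R,10R,13E)-labda-7,13-diene-2,15-diol | OC/C=C(\C)CC[C@@H]1C(C)=CC[C@@H]2C(C)(C)C[C@@H](O)C[C@@]12C | intermediate
19 | (2R,5R,9R,10R,13S,14S)-13,14-epoxylabd-7-ene-2,15-diol | OC[C@@H]3O[C@@]3(C)CC[C@@H]1C(C)=CC[C@@H]2C(C)(C)C[C@@H](O)C[C@@]12C | intermediate
20 | (2R,5R,9R,10R,13S,14R)-13,14-epoxy-15-iodolabd-7-en-2-ol | IC[C@@H]3O[C@@]3(C)CC[C@@H]1C(C)=CC[C@@H]2C(C)(C)C[C@@H](O)C[C@@]12C | intermediate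
21 | (2R,5R,9R,10R,13S)-labda-7,14-diene-2,13-diol | C=C[C@@](C)(O)CC[C@@H]1C(C)=CC[C@@H]2C(C)(C)C[C@@H](O)C[C@@]12C | intermediate
22 | (2R,5R,9R,10R,13S)-13-hydroxylabda-7,14-dien-2-yl 3-methylbut-2-enoate (CNP0252389.1) | C=C[C@@](C)(O)CC[C@@H]1C(C)=CC[C@@H]2C(C)(C)C[C@@H](OC(=O)C=C(C)C)C[C@@]12C | target

**Step count**
Total: 16 steps. Longest linear sequence: 12 steps (steps 1–5, then 10–16, from (R)-epichlorohydrin).

**Steps most likely to fail**

Step 11 (key step, proposed new method). Several things may go wrong: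
- reduction of the C4 or C10 radical by hydrogen-atom donors before ring closure;
- initiation at a trisubstituted alkene;
- chain addition of the sulfonyl radical to the isopropenyl group, or E/Z scrambling of the chain alkenes by reversible sulfonyl-radical addition;
- insufficient facial control by the C2 silyloxy group.

Fallback, setting out from 16 and returning at 17: the sulfone is first removed without moving the double bond by palladium-catalysed hydride displacement (PdCl2(dppp), LiBHEt3, THF, 0 °C) to give the all-E tetraene tert-butyl{[(2E,6E,10E,13R)-13-[(tert-butyldimethylsilyl)oxy]-3,7,11,15-tetramethylhexadeca-2,6,10,15-tetraen-1-yl]oxy}diphenylsilane F1. F1 is then folded by the known hydrogen-atom-transfer radical–polar crossover bicyclization (N,N′-bis(3,5-di-tert-butylsalicylidene)-1,2-cyclohexanediaminocobalt with divalent cobalt as precatalyst, N-fluoro-2,4,6-trimethylpyridinium tetrafluoroborate, PhSiH3, hexafluoroisopropanol-containing solvent, 0 °C). Here the C4 radical is oxidised to the cation, so the chain closes as a fast cation–olefin cascade that ends by proton loss. This would give 17 together with exocyclic and tetrasubstituted alkene isomers, which would have to be separated on AgNO3-impregnated silica; over-cyclization through C13=C14 would also have to be checked.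

Step 7. Over-oxidation to the enal, incomplete conversion and oxidation at other allylic positions may reduce throughput. Fallback, setting out from 11 and returning at 14: ene-type chlorination of the terminal trisubstituted alkene with HOCl (Ca(OCl)2, CO2, CH2Cl2/H2O, 0 °C) gives the transposed secondary allylic chloride tert-butyl{[(2E)-6-chloro-3,7-dimethylocta-2,7-dien-1-yl]oxy}diphenylsilane F2 (racemic at C6). Allylic sulfonylation with PhSO2Na and Pd(PPh3)4 (zerovalent palladium, cat.) in THF/MeOH should then place the sulfonyl group on the primary terminus with E geometry, giving 14 without passing through 12 and 13.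

Step 16. The acyl chloride may lose its conjugation through a vinylketene (giving the 3-methylbut-3-enoate), or the acylation may be sluggish. Fallback, setting out from 21 and returning at 22: Steglich esterification of the C2 hydroxyl with (diethoxyphosphoryl)acetic acid (DCC, DMAP, CH2Cl2) gives (2R,5R,9R,10R,13S)-13-hydroxylabda-7,14-dien-2-yl (diethoxyphosphoryl)acetate F3. Horner–Wadsworth–Emmons olefination with acetone (NaH, THF, excess acetone) then builds the 3-methylbut-2-enoate on the molecule, where no deconjugation pathway is open.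

**Further compounds**
F1 | step 11 | tert-butyl{[(2E,6E,10E,13R)-13-[(tert-butyldimethylsilyl)oxy]-3,7,11,15-tetramethylhexadeca-2,6,10,15-tetraen-1-yl]oxy}diphenylsilane | C=C(C)C[C@@H](O[Si](C)(C)C(C)(C)C)C/C(C)=C/CC/C(C)=C/CC/C(C)=C/CO[Si](c1ccccc1)(c1ccccc1)C(C)(C)C
F2 | step 7 | tert-butyl{[(2E)-6-chloro-3,7-dimethylocta-2,7-dien-1-yl]oxy}diphenylsilane | C=C(C)C(Cl)CC/C(C)=C/CO[Si](c1ccccc1)(c1ccccc1)C(C)(C)C
F3 | step 16 | (2R,5R,9R,10R,13S)-13-hydroxylabda-7,14-dien-2-yl (diethoxyphosphoryl)acetate | C=C[C@@](C)(O)CC[C@@H]1C(C)=CC[C@@H]2C(C)(C)C[C@@H](OC(=O)CP(=O)(OCC)OCC)C[C@@]12C
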